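Side-chain locants run from the benzylic C-1' to the ether carbon C-11'. The route rests on disconnecting, in the 14-membered aryl ether ring, the CH2–CH2 bond between C-8', the allylic methylene of the Z-configured C-6'=C-7' alkene, and C-9', the methylene beside the carbinol carbon C-10'. At the ketone level C-10' has a single enolisable α-carbon, because its other neighbour is the quaternary C-11' bearing the aryl ether oxygen. As a β-keto sulfone, C-9' is ionised by carbonate alone and displaces a primary Z-allylic bromide at C-8', closing the macrocycle in one operation with both alkene geometries intact. The precursor is an open-chain hydroquinone diether carrying both termini, assembled by cross-metathesis.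

Key step: step 9

Remark: the single stereocentre of the target (C-10') is read from the SMILES as R, the alkenes as 2'E (CO2H trans to C-1') and 6'Z (C-8' cis to C-5'); compounds 1, 4, 6, 8 and 9 are taken to be commercially available.

Step 1
Reactants: 1 4-(allyloxy)phenol
Product: 2 allyl 4-(triisopropylsilyloxy)phenyl ether
Conditions: iPr3SiCl, imidazole, DMF, rt
Reagents that add atoms: triisopropylsilyl chloride, CC(C)[Si](Cl)(C(C)C)C(C)C
Why: Imidazole-promoted silylation of the free phenol (silyl ether formation) should install a TIPS ether that withstands the 190 °C rearrangement, the carbonate alkylations and the lithiated sulfone used later.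

Step 2
Reactants: 2 allyl 4-(triisopropylsilyloxy)phenyl ether
Product: 3 2-allyl-4-(triisopropylsilyloxy)phenol
Conditions: PhNEt2, 190 °C, argon
Reagents that add atoms: none
Why: The aromatic Claisen rearrangement ([3,3]-sigmatropic shift, then tautomerisation) should move the allyl group to the ortho carbon, the two ortho positions being equivalent.

Step 3
Reactants: 3 2-allyl-4-(triisopropylsilyloxy)phenol; 4 ethyl 2-bromo-2-methylpropanoate
Product: 5 ethyl 2-[2-allyl-4-(triisopropylsilyloxy)phenoxy]-2-methylpropanoate
Conditions: Cs2CO3, 4 (3 equiv), MeCN, 60 °C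
Reagents that add atoms: none
Why: Williamson-type O-alkylation of the caesium phenoxide by the tertiary α-bromo ester (the usual fibrate ether synthesis) should give the hindered aryl ether, excess 4 offsetting its elimination to methacrylate.

Step 4
Reactants: 5 ethyl 2-[2-allyl-4-(triisopropylsilyloxy)phenoxy]-2-methylpropanoate; 6 methyl phenyl sulfone
Product: 7 3-[2-allyl-4-(triisopropylsilyloxy)phenoxy]-3-methyl-1-(phenylsulfonyl)butan-2-one
Conditions: 6 (2.2 equiv), n-BuLi (2.2 equiv), THF, −78 °C; then 5, −78 to 0 °C; aq NH4Cl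
Reagents that add atoms: none
Why: Claisen-type C-acylation of the lithiated sulfone by the non-enolisable ester should stop at the β-keto sulfone, because the second equivalent of carbanion deprotonates it as it forms.

Step 5
Reactants: 8 (4-carboxybutyl)triphenylphosphonium bromide; 9 1-(tert-butyldimethylsilyloxy)propan-2-one
Product: 11 methyl (Z)-7-(tert-butyldimethylsilyloxy)-6-methylhept-5-enoate, via sodium carboxylate 10 (not isolated)
Conditions: NaN(SiMe3)2 (2.1 equiv), THF, 0 °C; then 9, −78 °C to rt; then MeI, DMF, rt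
Reagents that add atoms: iodomethane, CI
Why: The Wittig reaction of a non-stabilised ylide with an α-silyloxy ketone (the Z-selective variant known for α-alkoxy ketones) should place the CH2OSi group cis to the chain, and the sodium carboxylate is then esterified in the same flask by SN2 methylation.

Step 6
Reactants: 11 methyl (Z)-7-(tert-butyldimethylsilyloxy)-6-methylhept-5-enoate
Product: 14 methyl (Z)-7-(tert-butyldimethylsilyloxy)-6-methyl-2-methylidenehept-5-enoate, via Mannich base 12 (not isolated), via ammonium iodide 13 (not isolated)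
Conditions: LiN(iPr)2, THF, −78 °C; CH2=NMe2+ I−, −78 °C to rt; then MeI, MeOH, rt; then aq NaHCO3, CH2Cl2, rt
Reagents that add atoms: dimethylmethylideneammonium iodide (Eschenmoser's salt), C=[N+](C)C.[I-]; iodomethane, CI (its methyl stays only in 13)
Why: Mannich reaction of the ester enolate with Eschenmoser's salt, N-methylation and base-induced β-elimination of trimethylamine (Eschenmoser methylenation) should give the 2-substituted acrylate without touching the Z-alkene.

Step 7
Reactants: 14 methyl (Z)-7-(tert-butyldimethylsilyloxy)-6-methyl-2-methylidenehept-5-enoate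
Product: 15 methyl (Z)-7-bromo-6-methyl-2-methylidenehept-5-enoate
Conditions: Ph3PBr2, CH2Cl2, 0 °C to rt
Reagents that add atoms: triphenylphosphine dibromide, BrP(Br)(c1ccccc1)(c1ccccc1)c1ccccc1
Why: Triphenylphosphine dibromide should convert the primary allylic silyl ether directly into the bromide through an oxyphosphonium ion displaced by bromide in an SN2 step (Appel-type), so the Z geometry is kept.

Step 8
Reactants: 7 3-[2-allyl-4-(triisopropylsilyloxy)phenoxy]-3-methyl-1-(phenylsulfonyl)butan-2-one; 15 methyl (Z)-7-bromo-6-methyl-2-methylidenehept-5-enoate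
Product: 16 methyl (2E,5Z)-7-bromo-6-methyl-2-{2-[2-(2-methyl-3-oxo-4-(phenylsulfonyl)butan-2-yl)oxy-5-(triisopropylsilyloxy)phenyl]ethylidene}hept-5-enoate
Conditions: second-generation Hoveyda–Grubbs catalyst [RuCl2(H2IMes)(=CH–C6H4–2-OiPr)] (10 mol %), 1,4-benzoquinone (20 mol %), 15 (3 equiv), CH2Cl2, 40 °C
Reagents that add atoms: none
Why: Olefin cross-metathesis between the terminal allyl arene and the non-dimerising 1,1-disubstituted acrylate should, under thermodynamic control, place the ester trans to the arylmethyl group (2'E), with benzoquinone suppressing allyl-to-propenyl migration and the trisubstituted alkene, allylic bromide and β-keto sulfone as bystanders.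

Step 9
Reactants: 16 methyl (2E,5Z)-7-bromo-6-methyl-2-{2-[2-(2-methyl-3-oxo-4-(phenylsulfonyl)butan-2-yl)oxy-5-(triisopropylsilyloxy)phenyl]ethylidene}hept-5-enoate
Product: 17 macrocyclic β-keto sulfone (14-membered ring closed between C-8' and C-9'; SO2Ph on C-9'; ketone at C-10'; methyl ester; aryl OTIPS; 2'E 6'Z)
Conditions: K2CO3 (5 equiv), MeCN, 50 °C, syringe-pump addition of 16 to a final concentration of about 1 mM
Reagents that add atoms: none
Why: Carbonate ionises only the C-9' methylene between ketone and sulfone (estimated pKa about 12), and the resulting soft enolate displaces bromide at the primary allylic C-8' in an intramolecular SN2 C-alkylation. The closest known reaction type is the high-dilution macrocyclisation of β-keto sulfones, β-keto esters and malonates onto allylic halides used for 14-membered carbocycles. The single ring formed is the 14-membered ring, closed in the 14-exo-tet mode. The only new stereocentre is the sulfonyl-bearing C-9', formed without control and erased in step 10, while direct displacement at the primary carbon leaves the 6'Z and 2'E geometries untouched. The step needs C- over O-alkylation, ring closure over oligomerisation, and reaction at C-9' rather than at the acidic C-1' methylene γ to the ester (whose dienolate would close a six-membered ring onto C-8'); the soft sulfonyl enolate, the slow addition and a base too weak to ionise C-1' should secure these in turn, and because C-11' is quaternary no regioisomeric enolate exists.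

Step 10
Reactants: 17 macrocyclic β-keto sulfone
Product: 18 macrocyclic ketone (C-9' now CH2; ketone at C-10'; methyl ester; aryl OTIPS; 2'E 6'Z)
Conditions: Al(Hg), THF/H2O 9:1, 0 °C to rt
Reagents that add atoms: none
Why: Reductive desulfonylation of a β-keto sulfone by aluminium amalgam (two-electron C–S cleavage to the enolate, then protonation) should remove the activating group under near-neutral conditions that spare the ester, the alkenes and the less easily reduced α-aryloxy ketone.

Step 11
Reactants: 18 macrocyclic ketone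
Product: 19 (10'R)-alcohol (methyl ester; aryl OTIPS; 2'E 6'Z)
Conditions: (S)-2-methyl-CBS-oxazaborolidine (0.3 equiv), catecholborane (2 equiv), toluene, −40 to −20 °C; then MeOH, pH 7 buffer
Reagents that add atoms: none
Why: In the Corey–Bakshi–Shibata reduction the ketone should bind the (S)-oxazaborolidine with the bulky C(CH3)2OAr group turned away from the catalyst, so that hydride is delivered to the face giving the (10'R)-alcohol, catecholborane being chosen because it neither hydroborates the alkenes nor reduces the ester.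

Step 12
Reactants: 19 (10'R)-alcohol
Product: 21 target, via phenol methyl ester 20 (not isolated)
Conditions: Bu4NF, THF, 0 °C; then LiOH, MeOH/H2O, rt (degassed); then 1 M HCl to pH 3
Reagents that add atoms: lithium hydroxide, [Li+].[OH-]
Why: Fluoride should cleave the aryl silyl ether and hydroxide then saponify the methyl ester (acyl–oxygen cleavage), conditions under which the C-10' stereocentre and both alkenes are not touched, and acidification releases the acid.

Compound list

1 | 4-(allyloxy)phenol | C=CCOc1ccc(O)cc1 | starting material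
2 | allyl 4-(triisopropylsilyloxy)phenyl ether | C=CCOc1ccc(O[Si](C(C)C)(C(C)C)C(C)C)cc1 | intermediate
3 | 2-allyl-4-(triisopropylsilyloxy)phenol | C=CCc1cc(O[Si](C(C)C)(C(C)C)C(C)C)ccc1O | intermediate
4 | ethyl 2-bromo-2-methylpropanoate | CCOC(=O)C(C)(C)Br | starting material
5 | ethyl 2-[2-allyl-4-(triisopropylsilyloxy)phenoxy]-2-methylpropanoate | CCOC(=O)C(C)(C)Oc1ccc(O[Si](C(C)C)(C(C)C)C(C)C)cc1CC=C | intermediate
6 | methyl phenyl sulfone | CS(=O)(=O)c1ccccc1 | starting material
7 | 3-[2-allyl-4-(triisopropylsilyloxy)phenoxy]-3-methyl-1-(phenylsulfonyl)butan-2-one | C=CCc1cc(O[Si](C(C)C)(C(C)C)C(C)C)ccc1OC(C)(C)C(=O)CS(=O)(=O)c1ccccc1 | intermediate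
8 | (4-carboxybutyl)triphenylphosphonium bromide | OC(=O)CCCC[P+](c1ccccc1)(c1ccccc1)c1ccccc1.[Br-] | starting material
9 | 1-(tert-butyldimethylsilyloxy)propan-2-one | CC(=O)CO[Si](C)(C)C(C)(C)C | starting material
10 | sodium (Z)-7-(tert-butyldimethylsilyloxy)-6-methylhept-5-enoate | [Na+].[O-]C(=O)CCC/C=C(/C)CO[Si](C)(C)C(C)(C)C | intermediate
11 | methyl (Z)-7-(tert-butyldimethylsilyloxy)-6-methylhept-5-enoate | COC(=O)CCC/C=C(/C)CO[Si](C)(C)C(C)(C)C | intermediate
12 | methyl (Z)-7-(tert-butyldimethylsilyloxy)-2-[(dimethylamino)methyl]-6-methylhept-5-enoate (racemic) | COC(=O)C(CN(C)C)CC/C=C(/C)CO[Si](C)(C)C(C)(C)C | intermediate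
13 | [(Z)-7-(tert-butyldimethylsilyloxy)-2-(methoxycarbonyl)-6-methylhept-5-enyl]trimethylammonium iodide (racemic) | COC(=O)C(C[N+](C)(C)C)CC/C=C(/C)CO[Si](C)(C)C(C)(C)C.[I-] | intermediate
14 | methyl (Z)-7-(tert-butyldimethylsilyloxy)-6-methyl-2-methylidenehept-5-enoate | COC(=O)C(=C)CC/C=C(/C)CO[Si](C)(C)C(C)(C)C | intermediate
15 | methyl (Z)-7-bromo-6-methyl-2-methylidenehept-5-enoate | COC(=O)C(=C)CC/C=C(/C)CBr | intermediate
16 | methyl (2E,5Z)-7-bromo-6-methyl-2-{2-[2-(2-methyl-3-oxo-4-(phenylsulfonyl)butan-2-yl)oxy-5-(triisopropylsilyloxy)phenyl]ethylidene}hept-5-enoate | BrC/C(C)=C\CC/C(C(=O)OC)=C\Cc1cc(O[Si](C(C)C)(C(C)C)C(C)C)ccc1OC(C)(C)C(=O)CS(=O)(=O)c1ccccc1 | intermediate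
17 | macrocyclic β-keto sulfone: 14-membered ring aryl C-1–O–C-11'(CH3)2–C-10'(=O)–C-9'H(SO2Ph)–C-8'H2–C-7'(CH3)=C-6'H–C-5'H2–C-4'H2–C-3'(CO2CH3)=C-2'H–C-1'H2–aryl C-2, OTIPS on aryl C-4, 2'E, 6'Z, racemic at C-9' | C/C1=C/CC/C(C(=O)OC)=C\Cc2cc(O[Si](C(C)C)(C(C)C)C(C)C)ccc2OC(C)(C)C(=O)C(S(=O)(=O)c2ccccc2)C1 | intermediate
18 | macrocyclic ketone: as 17 with C-9'H2 | C/C1=C/CC/C(C(=O)OC)=C\Cc2cc(O[Si](C(C)C)(C(C)C)C(C)C)ccc2OC(C)(C)C(=O)CC1 | intermediate
19 | (10'R)-alcohol: as 18 with (R)-CH(OH) at C-10' | C/C1=C/CC/C(C(=O)OC)=C\Cc2cc(O[Si](C(C)C)(C(C)C)C(C)C)ccc2OC(C)(C)[C@H](O)CC1 | intermediate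
20 | methyl ester of the target: as 19 with free OH on aryl C-4 | C/C1=C/CC/C(C(=O)OC)=C\Cc2cc(O)ccc2OC(C)(C)[C@H](O)CC1 | intermediate
21 | (2'E,6'Z,10'R) 14-membered aryl ether with CO2H on C-3', CH3 on C-7', OH on C-10', two CH3 on C-11', OH on aryl C-4 | C/C1=C/CC/C(C(=O)O)=C\Cc2cc(O)ccc2OC(C)(C)[C@H](O)CC1 | target

Total step count: 12. Longest linear sequence: 9 steps (steps 1, 2, 3, 4, 8, 9, 10, 11, 12).

Steps most likely to fail

Step 9. Intermolecular alkylation (oligomerisation) or O-alkylation of the enolate may outrun the 14-membered C–C closure. The fallback forms the same bond by palladium-templated allylic alkylation (Tsuji–Trost) under neutral conditions. It sets out from 14 and comes back at 17. HF·pyridine in THF would remove the silyl group of 14 to give methyl (Z)-7-hydroxy-6-methyl-2-methylidenehept-5-enoate F1. Methyl chloroformate and pyridine would convert it into methyl (Z)-7-[(methoxycarbonyl)oxy]-6-methyl-2-methylidenehept-5-enoate F2. Cross-metathesis of F2 with 7 under the conditions of step 8 would give the open-chain allylic carbonate (16 with OCO2CH3 in place of Br) F3. Slow addition of F3 to Pd(PPh3)4 (zerovalent palladium) and dppe in THF at 65 °C would ionise the carbonate to a π-allyl palladium species; the methoxide set free deprotonates C-9', and attack at the less hindered C-8' terminus would give 17. Here ring closure must be faster than syn–anti equilibration of the π-allyl intermediate if the 6'Z geometry is to be kept.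

Step 8. Migration of the allyl double bond into conjugation with the arene and self-metathesis of the allyl arene may outpace the slow coupling with the 1,1-disubstituted acrylate. The fallback builds the C-2'=C-3' bond by a stabilised Wittig reaction. It sets out from 7 and 11 and comes back at 16.
- Lemieux–Johnson cleavage of the allyl group of 7 (OsO4 cat., NaIO4, 2,6-lutidine, dioxane/H2O) would give 2-[2-(2-methyl-3-oxo-4-(phenylsulfonyl)butan-2-yl)oxy-5-(triisopropylsilyloxy)phenyl]acetaldehyde F4.
- Ester 11 would be brominated at C-2 (LiN(iPr)2, THF, −78 °C; CBr4) to methyl (Z)-2-bromo-7-(tert-butyldimethylsilyloxy)-6-methylhept-5-enoate F5.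
- Heating F5 with PPh3 in toluene at 80 °C would give [(Z)-7-(tert-butyldimethylsilyloxy)-1-methoxy-6-methyl-1-oxohept-5-en-2-yl]triphenylphosphonium bromide F6.
- Aqueous NaOH/CH2Cl2 would deprotonate F6 to the stabilised ylide methyl (Z)-7-(tert-butyldimethylsilyloxy)-6-methyl-2-(triphenylphosphoranylidene)hept-5-enoate F7.
- Wittig reaction of F4 with F7 in CH2Cl2 at rt should give, E-selectively as usual for α-alkyl ester ylides, the silyl ether (16 with OSi(CH3)2C(CH3)3 in place of Br) F8.
- Camphorsulfonic acid in MeOH at 0 °C would cleave the primary alkyl silyl ether but not the aryl TIPS ether, giving the allylic alcohol (16 with OH in place of Br) F9.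
- CBr4/PPh3 in CH2Cl2 (Appel reaction) would convert F9 into 16.

Step 11. Facial discrimination may be insufficient, or turnover slow, at the hindered macrocyclic ketone flanked by the quaternary ether carbon. The fallback is a classical resolution. It sets out from 18 and comes back at 19. NaBH4 in MeOH at 0 °C would reduce 18 without stereocontrol to the racemic C-10' alcohol F10. Esterification with (S)-O-methylmandelic acid (EDC, DMAP, CH2Cl2) would give two diastereomeric esters separable by chromatography, the (10'R) (S)-O-methylmandelate F11 and the (10'S) (S)-O-methylmandelate F12. Methanolysis of F11 (K2CO3, MeOH, rt), which leaves the methyl ester as it is, would give 19.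

Further compounds

F1 | step 9 | methyl (Z)-7-hydroxy-6-methyl-2-methylidenehept-5-enoate | COC(=O)C(=C)CC/C=C(/C)CO
F2 | step 9 | methyl (Z)-7-[(methoxycarbonyl)oxy]-6-methyl-2-methylidenehept-5-enoate | COC(=O)OC/C(C)=C\CCC(=C)C(=O)OC
F3 | step 9 | open-chain allylic methyl carbonate (16 with OCO2CH3 in place of Br) | COC(=O)OC/C(C)=C\CC/C(C(=O)OC)=C\Cc1cc(O[Si](C(C)C)(C(C)C)C(C)C)ccc1OC(C)(C)C(=O)CS(=O)(=O)c1ccccc1
F4 | step 8 | 2-[2-(2-methyl-3-oxo-4-(phenylsulfonyl)butan-2-yl)oxy-5-(triisopropylsilyloxy)phenyl]acetaldehyde | O=CCc1cc(O[Si](C(C)C)(C(C)C)C(C)C)ccc1OC(C)(C)C(=O)CS(=O)(=O)c1ccccc1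
F5 | step 8 | methyl (Z)-2-bromo-7-(tert-butyldimethylsilyloxy)-6-methylhept-5-enoate (racemic) | COC(=O)C(Br)CC/C=C(/C)CO[Si](C)(C)C(C)(C)C
F6 | step 8 | [(Z)-7-(tert-butyldimethylsilyloxy)-1-methoxy-6-methyl-1-oxohept-5-en-2-yl]triphenylphosphonium bromide | COC(=O)C(CC/C=C(/C)CO[Si](C)(C)C(C)(C)C)[P+](c1ccccc1)(c1ccccc1)c1ccccc1.[Br-]
F7 | step 8 | methyl (Z)-7-(tert-butyldimethylsilyloxy)-6-methyl-2-(triphenylphosphoranylidene)hept-5-enoate | COC(=O)C(CC/C=C(/C)CO[Si](C)(C)C(C)(C)C)=P(c1ccccc1)(c1ccccc1)c1ccccc1
F8 | step 8 | open-chain (2E,5Z) silyl ether (16 with OSi(CH3)2C(CH3)3 in place of Br) | CC(C)(C)[Si](C)(C)OC/C(C)=C\CC/C(C(=O)OC)=C\Cc1cc(O[Si](C(C)C)(C(C)C)C(C)C)ccc1OC(C)(C)C(=O)CS(=O)(=O)c1ccccc1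
F9 | step 8 | open-chain (2E,5Z) allylic alcohol (16 with OH in place of Br) | OC/C(C)=C\CC/C(C(=O)OC)=C\Cc1cc(O[Si](C(C)C)(C(C)C)C(C)C)ccc1OC(C)(C)C(=O)CS(=O)(=O)c1ccccc1
F10 | step 11 | racemic C-10' alcohol (19 without configuration at C-10') | C/C1=C/CC/C(C(=O)OC)=C\Cc2cc(O[Si](C(C)C)(C(C)C)C(C)C)ccc2OC(C)(C)C(O)CC1
F11 | step 11 | (10'R) alcohol (S)-O-methylmandelate | C/C1=C/CC/C(C(=O)OC)=C\Cc2cc(O[Si](C(C)C)(C(C)C)C(C)C)ccc2OC(C)(C)[C@H](OC(=O)[C@@H](OC)c2ccccc2)CC1
F12 | step 11 | (10'S) alcohol (S)-O-methylmandelate | C/C1=C/CC/C(C(=O)OC)=C\Cc2cc(O[Si](C(C)C)(C(C)C)C(C)C)ccc2OC(C)(C)[C@@H](OC(=O)[C@@H](OC)c2ccccc2)CC1
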